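The earlier runs and the new flask were computed for an exercise, and the scatter is random.

Start with the easy step. In the earlier runs over-reaction product climbs as target stands in the flask, so I take its rate as k·c(target), first-order in target. This gives a rule for any flask where that rate law holds. Exposure time is the hours of present target the flask has held, c(over-reaction product)/(k·c(target)). The share asked for, a selectivity, is then 1/(1+k·exposure).

| flask | substrate | reagent | free catalyst | remark | time |
|---|---|---|---|---|---|
| ochre | 20 mM | 1 equiv | 20 mol% | run made earlier |  |
| grey | 20 mM | 1 equiv | 28 mol% | run made earlier |  |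
| violet | 40 mM | 1 equiv | 20 mol% | run made earlier |  |
| Thursday's | 20 mM | 1.00 equiv | 20 mol% | one stirred flow tank at steady state, fed with the mixture as stated, mean residence time 40 h |  |
| Sunday's | 20 mM (fed, over 32.0 h) | 1.00 equiv | 20 mol% | a stirred flask in which substrate is dosed at a steady rate over 32.0 h without added volume, worked up at 40 h | 40 h |
| Saturday's | 20 mM | 1.00 equiv | 20 mol% | everything together in a closed stirred flask, run for 40 h | 40 h |
| Friday's | 20 mM | 1.00 equiv (fed, over 32.0 h) | 20 mol% | all but reagent at the start; reagent goes in evenly over 32.0 h, the run ends at 40 h | 40 h |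

- ochre (time / h: target / %, over-reaction product / %): 6.00: 1.9, 0.1; 12.0: 5.4, 0.5; 20.0: 9.0, 1.6; 25.0: 10.1, 2.2; 30.0: 11.4, 2.8; 40.0: 12.2, 4.0
- grey (time / h: target / %, over-reaction product / %): 4.00: 1.3, 0; 6.00: 2.8, 0; 10.0: 6.2, 0.5; 20.0: 11.8, 1.8; 30.0: 15.0, 3.3; 50.0: 16.9, 8.6
- violet (time / h: target / %, over-reaction product / %): 4.00: 2.5, 0.2; 12.0: 8.9, 0.5; 20.0: 13.9, 2.1; 30.0: 17.5, 4.6; 50.0: 19.1, 10.8

(scatter of a reading: 0.3 percentage points)

* the set-up with the highest share of target in all that became target or over-reaction product, at the outlet or at the end ("none" if the first two lie within 2 percentage points) (Thursday's / Sunday's / Saturday's / Friday's / none)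
* share of target in all that became target or over-reaction product, at the outlet or at the end, Thursday's
* share of target in all that became target or over-reaction product, at the outlet or at the end, Sunday's
* share of target in all that became target or over-reaction product, at the outlet or at the end, Saturday's
* share of target in all that became target or over-reaction product, at the outlet or at the end, Friday's

Which numbers must be good? Saturday's repeats the ochre recipe, so its share can be read at 40.0 h without k: 75.3%. Thursday's tank has an exposure equal to its residence time, 40 h, so it hangs on k. Ochre's late rise gives 0.0113 h⁻¹ and a share of 68.9%. Grey's late rise gives the ageing constant 0.0166 h⁻¹ and 60.1%. That gap is 8.8 percentage points, and the margin is 2 points, so k matters here.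

I trust grey, whose over-reaction product rises further than ochre's, and violet reads 0.0169 h⁻¹. Ochre's exposure at its last reading is then 19.7 h, shorter than the tank's, so I put Thursday's last. Both fed flasks make target later, so I put them above Saturday's. I can't rank them, since substrate and reagent always moved together in the earlier runs.

The forecast gave 66%, 80%, 75.5% and 77% for Thursday's, Sunday's, Saturday's and Friday's, and said “Sunday's is a tentative best”.

The flasks give 62.5%, 74.7%, 72.4% and 79.5% in that order, so Friday's comes first.

    reagent + free catalyst → catalyst intermediate A (k = 17.0 M⁻¹ h⁻¹)
    substrate + catalyst intermediate A → catalyst intermediate B (k = 24.0 M⁻¹ h⁻¹)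
    catalyst intermediate B → catalyst intermediate C (k = 0.100 h⁻¹)
    catalyst intermediate C ⇌ free catalyst + target (K = 1.60 M, k = 19.0 h⁻¹)
    target → over-reaction product (k = 0.0150 h⁻¹)
    catalyst intermediate A → spent catalyst (k = 0.350 h⁻¹)
    2 reagent → self-condensation product (k = 0.700 M⁻¹ h⁻¹)

On Saturday's, with substrate as charged, catalyst intermediate A has a half-life of 1.4 h towards substrate and 1.98 h towards spent catalyst. On Sunday's, where substrate comes in slowly, spent catalyst stands at 86.2% after 20.0 h, against 58.5% on Saturday's. Taken with the constant read from grey, 0.0166 h⁻¹, Sunday's share of 74.7% at 40 h gives an estimated exposure of 20.4 h. Read at 4.0 d, Sunday's flask holds 2.69% target at a share of 40.8%, and the same grey reading gives an estimated exposure of 87.4 h.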